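Numbering follows bicyclo[3.2.1]oct-3-en-8-one (C1 methoxy bridgehead, C5 allyl bridgehead, C6 CHMe, C7 CHAr, C8 ketone). The route rests on cutting the cyclopentanone ring C1–C7–C6–C5–C8 back to a cyclobutane in which C7 is still bonded to C8. All eight skeletal carbons are then one linear oxygenated tetraene, C7=C8–C1=C2–C3=C4–C5=C6, formed by double enol silylation of a 2-methoxy-1,3-diketone. A thermal 8π–6π electrocyclization cascade joins C6–C7 and C5–C8 in one operation, exploiting the ketone oxygen at C8 and the C3=C4 enol ether as parts of the polyene; a semipinacol shift of C7 from C8 to C1 then gives the bicyclo[3.2.1] core.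

Key step: step 8

Remark 1: the tetraene of step 8 is achiral, so 15 to 18 are racemates whose SMILES show the enantiomer that leads to the target; step 10 selects that enantiomer by kinetic resolution.
Remark 2: pyran 8 and the open cis-dienone 7 are valence tautomers that interconvert at room temperature, so step 7 draws on this equilibrium; 13 is written open-chain although it can close to the analogous pyran.
Remark 3: in the Why lines, C1 to C8 always mean the positions the atoms take in the target.

Step 1
Reactants: 1 but-2-yn-1-ol; 2 allylmagnesium bromide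
Product: 3 (2E)-2-(prop-2-en-1-yl)but-2-en-1-ol
Conditions: 2 (2.5 equiv), CuI (10 mol %), THF, −20 °C to rt; aq NH4Cl
Reagents that add atoms: none
Why: Hydroxyl-directed anti carbomagnesiation of the propargylic alkoxide should put the allyl group on the alkyne carbon next to CH2O and, through the five-membered magnesium chelate, leave the methyl cis to the allyl group after protonation, which fixes the E alkene of the future C5–C6 unit.

Step 2
Reactants: 3 (2E)-2-(prop-2-en-1-yl)but-2-en-1-ol
Product: 4 (2E)-2-ethylidenepent-4-enal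
Conditions: MnO2, CH2Cl2, rt
Reagents that add atoms: none
Why: MnO2 oxidizes the allylic alcohol chemoselectively to the enal and should leave the isolated terminal alkene and the alkene geometry untouched (allylic alcohol oxidation).

Step 3
Reactants: 4 (2E)-2-ethylidenepent-4-enal; 5 1,3-dimethoxypropan-2-one
Product: 6 (3Z,5E)-1,3-dimethoxy-5-(prop-2-en-1-yl)hepta-3,5-dien-2-one
Conditions: 5 (3 equiv), KOH (0.2 equiv), MeOH, 0 °C to rt
Reagents that add atoms: none
Why: Crossed aldol condensation of the symmetrical ketone, used in excess, with an enal that has no alpha hydrogen should give the mono-dienone, and the reversible dehydration should settle on the isomer with the acyl group trans to the dienyl carbon.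

Step 4
Reactants: 6 (3Z,5E)-1,3-dimethoxy-5-(prop-2-en-1-yl)hepta-3,5-dien-2-one
Product: 8 3-allyl-5-methoxy-6-(methoxymethyl)-2-methyl-2H-pyran (racemic), via cis-dienone 7 (not isolated)
Conditions: hν (350 nm), MeCN, rt
Reagents that add atoms: none
Why: Photochemical isomerization of the methoxy enone double bond from 3Z (acyl trans to the dienyl carbon) to 3E (acyl cis) gives 7, which should close thermally by oxa-6π electrocyclization to a pyran that absorbs far less at this wavelength, so the cis geometry of the future C3=C4 bond is stored in the ring and the ethylidene geometry is reset to E whenever the pyran reopens.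

Step 5
Reactants: 9 homovanillic acid
Product: 10 tert-butyldimethylsilyl [4-(tert-butyldimethylsilyloxy)-3-methoxyphenyl]acetate
Conditions: TBSCl (2.2 equiv), imidazole, DMF, rt
Reagents that add atoms: tert-butyldimethylsilyl chloride, CC(C)(C)[Si](C)(C)Cl
Why: Imidazole-promoted silylation should cap the phenol as a silyl ether and the acid as a silyl ester in one operation (silyl protection).

Step 6
Reactants: 10 tert-butyldimethylsilyl [4-(tert-butyldimethylsilyloxy)-3-methoxyphenyl]acetate
Product: 11 [4-(tert-butyldimethylsilyloxy)-3-methoxyphenyl]acetyl chloride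
Conditions: (COCl)2, DMF (cat.), CH2Cl2, 0 °C to rt
Reagents that add atoms: oxalyl chloride, O=C(Cl)C(=O)Cl
Why: The Vilsmeier-type reagent from oxalyl chloride and DMF converts a silyl ester directly into the acid chloride under neutral conditions, so the aryl silyl ether should survive.

Step 7
Reactants: 8 3-allyl-5-methoxy-6-(methoxymethyl)-2-methyl-2H-pyran; 11 [4-(tert-butyldimethylsilyloxy)-3-methoxyphenyl]acetyl chloride
Product: 13 (5E,7E)-1-[4-(tert-butyldimethylsilyloxy)-3-methoxyphenyl]-3,5-dimethoxy-7-(prop-2-en-1-yl)nona-5,7-diene-2,4-dione (racemic at C3), via lithium enolate 12 (not isolated)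
Conditions: 8, LiN(SiMe3)2 (2.2 equiv), THF, 0 °C, then −78 °C; 11, −78 to 0 °C; aq NH4Cl
Reagents that add atoms: none
Why: Pyran 8 is in mobile equilibrium with its open valence tautomer (Remark 2), whose methoxymethyl group carries the only alpha hydrogens of the ketone, so LiN(SiMe3)2 should drain the equilibrium into the chelated Z lithium enolate 12, and C-acylation of 12 by the acid chloride, with the second equivalent of base taking up the more acidic product (Claisen-type acylation), should give the 2-methoxy-1,3-diketone without touching the dienone geometry.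

Step 8
Reactants: 13 (5E,7E)-1-[4-(tert-butyldimethylsilyloxy)-3-methoxyphenyl]-3,5-dimethoxy-7-(prop-2-en-1-yl)nona-5,7-diene-2,4-dione
Product: 16 rac-6-allyl-1,3-bis(tert-butyldimethylsilyloxy)-8-[4-(tert-butyldimethylsilyloxy)-3-methoxyphenyl]-2,4-dimethoxy-7-methylbicyclo[4.2.0]octa-2,4-diene (cis ring fusion; 8-aryl endo; 7-methyl exo), via tetraene 14 (not isolated), via cyclooctatriene 15 (not isolated)
Conditions: TBSOTf (2.5 equiv), Et3N (4 equiv), toluene, 0 °C; then 70 °C
Reagents that add atoms: tert-butyldimethylsilyl trifluoromethanesulfonate, CC(C)(C)[Si](C)(C)OS(=O)(=O)C(F)(F)F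
Why: Soft double enolization turns the 2-methoxy-1,3-diketone into bis(silyl) dienol ether 14, a tetraene that holds all eight ring carbons of the target in one chain (C7=C8–C1=C2–C3=C4–C5=C6). Thermal conrotatory 8π electrocyclization joins the chain ends C7 and C6 to give cyclooctatriene 15, and disrotatory 6π electrocyclization of its triene then joins C8 to C5 and closes the cis-fused cyclobutane and cyclohexadiene rings; this is the 8π–6π electrocyclization cascade known from polyene natural products. The trans relation of aryl and methyl follows from conrotation of the two outward-pointing terminal groups (Z enol silane at C7=C8 with aryl cis to OSi, E ethylidene at C5=C6), and the cis ring fusion follows from disrotation. Which of the two trans groups lies endo is decided in the reversible 6π step, where the aryl group should avoid the bulky silyloxy group on the neighbouring ring-fusion carbon C8 and sit endo, with the methyl exo. The step needs the helical tetraene with both inner double bonds cis: the C3=C4 geometry comes from pyran 8, whereas the two enol silane double bonds (C7=C8 and C1=C2) can equilibrate through the ammonium triflate present, so the reactive isomer is drained by the irreversible 8π closure. No stereocenter exists before this step, so 16 forms as a racemate.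

Step 9
Reactants: 16 rac-6-allyl-1,3-bis(tert-butyldimethylsilyloxy)-8-[4-(tert-butyldimethylsilyloxy)-3-methoxyphenyl]-2,4-dimethoxy-7-methylbicyclo[4.2.0]octa-2,4-diene
Product: 18 (1S,5R,6R,7S)-5-allyl-7-(4-hydroxy-3-methoxyphenyl)-1,3-dimethoxy-6-methylbicyclo[3.2.1]oct-3-ene-2,8-dione (racemate), via bromo silyl enol ether 17 (not isolated)
Conditions: NBS (1.05 equiv), NaHCO3, CH2Cl2, −78 °C; then Bu4NF, AcOH, THF, 0 °C
Reagents that add atoms: none
Why: Bromination at the C4 terminus of the electron-rich trioxygenated diene gives an oxygen-stabilized allyl cation whose C1 end adjoins the cyclobutanol silyl ether, so a strain-releasing semipinacol 1,2-shift of the benzylic carbon C7 from C8 to C1 (halonium-induced semipinacol ring expansion, with retention at C7, the C8–C7 bond being aligned with the empty orbital at C1 whereas the C8–C5 bond lies in the plane of the six-membered ring) should form the C8 ketone and the quaternary C1–OMe center, after which fluoride desilylates the enol ether, expels bromide to restore the C3=C4 methoxy enone and frees the phenol.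

Step 10
Reactants: 18 (1S,5R,6R,7S)-5-allyl-7-(4-hydroxy-3-methoxyphenyl)-1,3-dimethoxy-6-methylbicyclo[3.2.1]oct-3-ene-2,8-dione (racemate)
Product: 19 (1R,2S,5R,6R,7S)-5-allyl-2-hydroxy-7-(4-hydroxy-3-methoxyphenyl)-1,3-dimethoxy-6-methylbicyclo[3.2.1]oct-3-en-8-one
Conditions: (R)-2-methyl-CBS-oxazaborolidine (0.5 equiv), catecholborane (1.6 equiv), toluene, −78 °C, stopped near half conversion; chromatography
Reagents that add atoms: none
Why: In this CBS reduction the C2 carbonyl should be reached only from the exo face (the side of the C8 bridge, anti to the endo aryl group), which gives the 2S alcohol, and the (R)-oxazaborolidine, which treats the fully substituted C1 as the large group, should deliver hydride to that face only for the enantiomer shown, so the catalyst acts as a kinetic resolution that leaves the mirror-image diketone unreduced and separable.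

Compound list
1 | but-2-yn-1-ol | CC#CCO | starting material
2 | allylmagnesium bromide | C=CC[Mg]Br | starting material
3 | (2E)-2-(prop-2-en-1-yl)but-2-en-1-ol | C/C=C(/CO)CC=C | intermediate
4 | (2E)-2-ethylidenepent-4-enal | C/C=C(/C=O)CC=C | intermediate
5 | 1,3-dimethoxypropan-2-one | COCC(=O)COC | starting material
6 | (3Z,5E)-1,3-dimethoxy-5-(prop-2-en-1-yl)hepta-3,5-dien-2-one | COCC(=O)/C(OC)=C/C(CC=C)=C/C | intermediate
7 | (3E,5E)-1,3-dimethoxy-5-(prop-2-en-1-yl)hepta-3,5-dien-2-one (cis-dienone, not isolated) | COCC(=O)/C(OC)=C\C(CC=C)=C\C | intermediate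
8 | 3-allyl-5-methoxy-6-(methoxymethyl)-2-methyl-2H-pyran (racemic) | CC1OC(COC)=C(OC)C=C1CC=C | intermediate
9 | homovanillic acid | COc1cc(CC(=O)O)ccc1O | starting material
10 | tert-butyldimethylsilyl [4-(tert-butyldimethylsilyloxy)-3-methoxyphenyl]acetate | COc1cc(CC(=O)O[Si](C)(C)C(C)(C)C)ccc1O[Si](C)(C)C(C)(C)C | intermediate
11 | [4-(tert-butyldimethylsilyloxy)-3-methoxyphenyl]acetyl chloride | COc1cc(CC(=O)Cl)ccc1O[Si](C)(C)C(C)(C)C | intermediate
12 | lithium (1Z,3E,5E)-1,3-dimethoxy-5-(prop-2-en-1-yl)hepta-1,3,5-trien-2-olate (lithium enolate, not isolated) | CO/C=C(\[O-])/C(OC)=C\C(CC=C)=C\C.[Li+] | intermediate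
13 | (5E,7E)-1-[4-(tert-butyldimethylsilyloxy)-3-methoxyphenyl]-3,5-dimethoxy-7-(prop-2-en-1-yl)nona-5,7-diene-2,4-dione (racemic at C3) | COc1cc(CC(=O)C(OC)C(=O)/C(OC)=C\C(CC=C)=C\C)ccc1O[Si](C)(C)C(C)(C)C | intermediate
14 | (1Z,3Z,5E,7E)-2,4-bis(tert-butyldimethylsilyloxy)-1-[4-(tert-butyldimethylsilyloxy)-3-methoxyphenyl]-3,5-dimethoxy-7-(prop-2-en-1-yl)nona-1,3,5,7-tetraene (not isolated) | CC(C)(C)[Si](C)(C)Oc1ccc(/C=C(O[Si](C)(C)C(C)(C)C)/C(OC)=C(O[Si](C)(C)C(C)(C)C)\C(OC)=C/C(CC=C)=C/C)cc1OC | intermediate
15 | rac-trans-1-allyl-4,6-bis(tert-butyldimethylsilyloxy)-7-[4-(tert-butyldimethylsilyloxy)-3-methoxyphenyl]-3,5-dimethoxy-8-methylcycloocta-1,3,5-triene (not isolated) | C[C@@H]1[C@@H](c2ccc(O[Si](C)(C)C(C)(C)C)c(OC)c2)C(O[Si](C)(C)C(C)(C)C)=C(OC)C(O[Si](C)(C)C(C)(C)C)=C(OC)C=C1CC=C | intermediate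
16 | rac-6-allyl-1,3-bis(tert-butyldimethylsilyloxy)-8-[4-(tert-butyldimethylsilyloxy)-3-methoxyphenyl]-2,4-dimethoxy-7-methylbicyclo[4.2.0]octa-2,4-diene (cis-fused; 8-aryl endo; 7-methyl exo) | C=CC[C@@]12C=C(OC)C(O[Si](C)(C)C(C)(C)C)=C(OC)[C@]1(O[Si](C)(C)C(C)(C)C)[C@H](c1ccc(O[Si](C)(C)C(C)(C)C)c(OC)c1)[C@H]2C | intermediate
17 | rac-5-allyl-4-bromo-2-(tert-butyldimethylsilyloxy)-7-[4-(tert-butyldimethylsilyloxy)-3-methoxyphenyl]-1,3-dimethoxy-6-methylbicyclo[3.2.1]oct-2-en-8-one (not isolated; bromide configuration open) | C=CC[C@@]12C(Br)C(OC)=C(O[Si](C)(C)C(C)(C)C)[C@@](OC)(C1=O)[C@H](c1ccc(O[Si](C)(C)C(C)(C)C)c(OC)c1)[C@H]2C | intermediate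
18 | (1S,5R,6R,7S)-5-allyl-7-(4-hydroxy-3-methoxyphenyl)-1,3-dimethoxy-6-methylbicyclo[3.2.1]oct-3-ene-2,8-dione (racemate; enantiomer shown) | C=CC[C@@]12C=C(OC)C(=O)[C@@](OC)(C1=O)[C@H](c1ccc(O)c(OC)c1)[C@H]2C | intermediate
19 | (1R,2S,5R,6R,7S)-5-allyl-2-hydroxy-7-(4-hydroxy-3-methoxyphenyl)-1,3-dimethoxy-6-methylbicyclo[3.2.1]oct-3-en-8-one | C=CC[C@@]12C=C(OC)[C@H](O)[C@@](OC)(C1=O)[C@H](c1ccc(O)c(OC)c1)[C@H]2C | target

Total step count: 10. Longest linear sequence: 8 steps (steps 1 to 4 and 7 to 10).

Steps most likely to fail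

Step 8. The bis(silyl) dienol ether may not reach the helical geometry because the inner enol silane double bond stays trans. The 6π equilibrium may also rest on the side of the cyclooctatriene, since both ring-fusion carbons are fully substituted, or the closure may place the aryl group exo. Fallback: the two bonds are made by a triplet-sensitized intramolecular [2+2] photocycloaddition instead of the thermal cascade. It sets out from 13, which is silylated as before at 0 °C to 14, and 14 is irradiated at 450 nm with Ir(ppy)3 (tris(2-phenylpyridinato)iridium) in toluene. Energy transfer to the aryl diene unit should give a 1,4-biradical that closes the six-membered ring first and the cyclobutane second, independent of the ground-state geometry of the enol silane double bonds. It comes back to the route at 16 and needs no compound outside the list (F0).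

Step 9. Bromination may occur at the aryl ring or the allyl group, the cation may be captured without migration, or C5 may migrate in place of C7. Fallback: the shift is separated from the oxidation. It sets out from 16. TfOH (1 equiv, CH2Cl2, −78 °C) protonates C4 and should trigger the same semipinacol shift, giving rac-5-allyl-2-(tert-butyldimethylsilyloxy)-7-[4-(tert-butyldimethylsilyloxy)-3-methoxyphenyl]-1,3-dimethoxy-6-methylbicyclo[3.2.1]oct-2-en-8-one F1. Saegusa–Ito oxidation with Pd(OAc)2 in MeCN then restores the C3=C4 double bond and gives the aryl silyl ether of the diketone, rac-5-allyl-7-[4-(tert-butyldimethylsilyloxy)-3-methoxyphenyl]-1,3-dimethoxy-6-methylbicyclo[3.2.1]oct-3-ene-2,8-dione F2. Bu4NF with AcOH removes the aryl silyl group and the fallback comes back to the route at 18.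

Step 10. The oxazaborolidine may discriminate the enantiomers poorly, or reduction of the C8 ketone may compete. Fallback: reduction and resolution are separated. It sets out from 18. Luche reduction (NaBH4, CeCl3·7H2O, MeOH, −78 °C) should reduce both enantiomers by the same exo attack and give 19 as a racemate, together with its mirror image, (1S,2R,5S,6S,7R)-5-allyl-2-hydroxy-7-(4-hydroxy-3-methoxyphenyl)-1,3-dimethoxy-6-methylbicyclo[3.2.1]oct-3-en-8-one F3. Esterification of the phenol with (2S)-2-methoxy-2-phenylacetic acid (DCC, DMAP) gives the diastereomeric esters, the (2S)-2-methoxy-2-phenylacetate of 19, F4, and the (2S)-2-methoxy-2-phenylacetate of the enantiomer of 19, F5, which are separated on silica. K2CO3 in MeOH cleaves F4 and the fallback comes back to the route at 19.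

Further compounds
F0 | step 8 | none | none
F1 | step 9 | rac-5-allyl-2-(tert-butyldimethylsilyloxy)-7-[4-(tert-butyldimethylsilyloxy)-3-methoxyphenyl]-1,3-dimethoxy-6-methylbicyclo[3.2.1]oct-2-en-8-one | C=CC[C@@]12CC(OC)=C(O[Si](C)(C)C(C)(C)C)[C@@](OC)(C1=O)[C@H](c1ccc(O[Si](C)(C)C(C)(C)C)c(OC)c1)[C@H]2C
F2 | step 9 | rac-5-allyl-7-[4-(tert-butyldimethylsilyloxy)-3-methoxyphenyl]-1,3-dimethoxy-6-methylbicyclo[3.2.1]oct-3-ene-2,8-dione | C=CC[C@@]12C=C(OC)C(=O)[C@@](OC)(C1=O)[C@H](c1ccc(O[Si](C)(C)C(C)(C)C)c(OC)c1)[C@H]2C
F3 | step 10 | (1S,2R,5S,6S,7R)-5-allyl-2-hydroxy-7-(4-hydroxy-3-methoxyphenyl)-1,3-dimethoxy-6-methylbicyclo[3.2.1]oct-3-en-8-one | C=CC[C@]12C=C(OC)[C@@H](O)[C@](OC)(C1=O)[C@@H](c1ccc(O)c(OC)c1)[C@@H]2C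
F4 | step 10 | 4-[(1R,2S,5R,6R,7S)-5-allyl-2-hydroxy-1,3-dimethoxy-6-methyl-8-oxobicyclo[3.2.1]oct-3-en-7-yl]-2-methoxyphenyl (2S)-2-methoxy-2-phenylacetate | C=CC[C@@]12C=C(OC)[C@H](O)[C@@](OC)(C1=O)[C@H](c1ccc(OC(=O)[C@@H](OC)c3ccccc3)c(OC)c1)[C@H]2C
F5 | step 10 | 4-[(1S,2R,5S,6S,7R)-5-allyl-2-hydroxy-1,3-dimethoxy-6-methyl-8-oxobicyclo[3.2.1]oct-3-en-7-yl]-2-methoxyphenyl (2S)-2-methoxy-2-phenylacetate | C=CC[C@]12C=C(OC)[C@@H](O)[C@](OC)(C1=O)[C@@H](c1ccc(OC(=O)[C@@H](OC)c3ccccc3)c(OC)c1)[C@@H]2C
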